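## Retrosynthetic overview

1. Numbering: bicyclo[3.3.1]nonane with bridgeheads C1 and C5, one-carbon bridge C9, and bridges C2–C3–C4 and C6–C7–C8. The strategy rests on the bridge C6–C7–C8: quaternary C8 (methyl, 4-methylpent-3-enyl) next to bridgehead C1 is C3 of a geranyl unit whose C1 and C2 are C6 and C7.
2. Key disconnection C1–C8: C8 is the tertiary carbon of a (2R,3R)-2,3-epoxygeranyl group on C5 of a 6,6-dialkyl-1,5-dimethoxycyclohexa-1,4-diene. Lewis-acid epoxide opening by one enol-ether arm closes ring C1–C9–C5–C6–C7–C8 and sets C1, C5 and C8.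
3. After ring closure: C2 carbonyl by allylic oxidation; C7 oxygen to ketone to methylene, then exo-face hydroboration and B-alkyl Suzuki–Miyaura coupling (endo prenyl); C1 prenyl by bridgehead lithiation; C3 aroyl by vinyl lithiation; hydroxide unmasking.
4. Before: double C6 alkylation of 1,5-dimethoxycyclohexa-1,4-diene (Birch product of 1,3-dimethoxybenzene) with prenyl bromide and with the epoxy bromide from Sharpless epoxidation of geraniol.
5. Ring order: ring C1–C2–C3–C4–C5–C9 is the carbocycle of the arene; ring C1–C9–C5–C6–C7–C8 is closed second, in step 6.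

Key step: step 6

## Remarks on the chemistry

- The nucleophilic ring is used as the 1,5-dimethoxycyclohexa-1,4-diene (C2 still CH2), not as a 3,5-dimethoxycyclohexa-2,5-dienone. In the dienone the carbon that must attack C8 is the α-carbon of a vinylogous ester, a poor π-nucleophile, and its carbonyl would bind the silyl Lewis acid and open cationic allyl shifts toward phenols. The C2 carbonyl is therefore added after ring closure.
- The C9 oxocarbenium is expected to be trapped by the C7 oxygen, so the key-step product is written as the bridged methyl ketal. The free 7-hydroxy-2,9-dione is released two steps later.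
- The two enol-ether arms of the precursor are constitutionally equal but diastereotopic, because the epoxide is already chiral.
- At C7, "exo" means the side away from the C2–C3–C4 bridge and "endo" the side facing it. In every bicyclic compound the C8 methyl is on the C9 side (axial in the chair C1–C9–C5–C6–C7–C8) and the 4-methylpent-3-enyl chain is equatorial.
- The target is drawn as the given 4-hydroxy-2-oxo enol tautomer; it equilibrates with the 2-hydroxy-4-oxo form.

## Route

Step 1
Reactants: 1 1,3-dimethoxybenzene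
Product: 2 1,5-dimethoxycyclohexa-1,4-diene
Conditions: Li, NH3(l), t-BuOH, THF, −78 °C
Reagents that add atoms: none
Why: Birch reduction of the 1,3-dialkoxyarene protonates the two ring positions para to each other that carry no oxygen, which should give the 2,5-dihydro product with both enol ethers intact.

Step 2
Reactants: 2 1,5-dimethoxycyclohexa-1,4-diene; 3 prenyl bromide
Product: 5 1,5-dimethoxy-6-prenylcyclohexa-1,4-diene, via 6-lithio-1,5-dimethoxycyclohexa-1,4-diene 4 (not isolated)
Conditions: t-BuLi, THF, −78 °C; then 3, −78 °C → rt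
Reagents that add atoms: none
Why: Metalation of the doubly allylic CH2 flanked by the two methoxy-bearing carbons gives a pentadienyl anion that is alkylated at its central carbon by the allylic bromide (SN2 alkylation of a cyclohexadienyl anion).

Step 3
Reactants: 6 geraniol
Product: 7 (2R,3R)-2,3-epoxygeraniol
Conditions: Ti(Oi-Pr)4 (5 mol %), D-(−)-diethyl tartrate (6 mol %), t-BuOOH, 4 Å MS, CH2Cl2, −20 °C
Reagents that add atoms: tert-butyl hydroperoxide, CC(C)(C)OO
Why: Sharpless asymmetric epoxidation of the allylic alcohol; D-(−)-diethyl tartrate directs oxygen to the face that gives the (2R,3R) epoxide, and the 6,7-alkene, which has no directing hydroxyl, should stay untouched.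

Step 4
Reactants: 7 (2R,3R)-2,3-epoxygeraniol
Product: 9 (2S,3R)-2-(bromomethyl)-3-methyl-3-(4-methylpent-3-enyl)oxirane, via epoxygeranyl mesylate 8 (not isolated)
Conditions: MsCl, Et3N, CH2Cl2, −10 °C; then LiBr, THF, 0 °C → rt
Reagents that add atoms: lithium bromide, [Li+].[Br-]
Why: Mesylation followed by Finkelstein-type SN2 displacement at the primary carbon; neither epoxide carbon is touched, so both stereocentres are kept (the C2 descriptor becomes S only because CH2Br outranks C3).

Step 5
Reactants: 5 1,5-dimethoxy-6-prenylcyclohexa-1,4-diene; 9 epoxygeranyl bromide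
Product: 11 6-(epoxygeranyl)-1,5-dimethoxy-6-prenylcyclohexa-1,4-diene, via 6-lithio-1,5-dimethoxy-6-prenylcyclohexa-1,4-diene 10 (not isolated)
Conditions: t-BuLi, THF, −78 °C; then 9, −78 → −20 °C
Reagents that add atoms: none
Why: A second metalation at the now tertiary, doubly allylic C6 and SN2 alkylation of the pentadienyl anion at its central carbon by the primary bromide should create the quaternary centre; the epoxide carbons are more hindered than CH2Br and should not be attacked.

Step 6
Reactants: 11 6-(epoxygeranyl)-1,5-dimethoxy-6-prenylcyclohexa-1,4-diene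
Product: 13 bridged methyl ketal (7,9-epoxy-4,9-dimethoxy-8-methyl-8-(4-methylpent-3-enyl)-5-prenylbicyclo[3.3.1]non-3-ene), via C9 methyl oxocarbenium triflate 12 (not isolated)
Conditions: Me3SiOTf (0.5 equiv), 2,6-lutidine, CH2Cl2, −78 °C
Reagents that add atoms: none
Why: Me3SiOTf silylates the epoxide oxygen and the β-carbon of one methyl enol ether (C1) attacks the tertiary epoxide carbon C8 anti to the leaving oxygen, a cationic epoxide-opening carbocyclization of the kind established for 6,6-dialkyl-1,5-dimethoxycyclohexa-1,4-dienes and for epoxy-polyene cyclizations; the C9 oxocarbenium is then captured by the C7 silyl ether oxygen with loss of the silyl group, which returns the Lewis acid. Ring C1–C9–C5–C6–C7–C8 closes by 6-endo-tet opening at the epoxide (both epoxide carbons and the C1=C9 enol-ether bond end up inside the new ring), and the oxygen bridge C7–O–C9 closes a five-membered ring by 5-exo-trig addition to the oxocarbenium. C8 is set by inversion at the (3R) epoxide carbon, C7 is carried over unchanged from the (2R) carbon, and C1 and C5 follow from which diastereotopic arm reacts. Only one arm can reach C8 through a chair with the C7 oxygen and the homoprenyl chain equatorial and the C8 methyl axial, the other arm would need a boat; C9 is fixed by the cage. The step needs attack at the tertiary and not the secondary epoxide carbon, which the cation-stabilising substitution at C8 and the chair geometry should secure. It also needs the enol ether to outrun the C5 prenyl alkene, which could close a six-membered ring onto C8; the enol ether is by far the better π-nucleophile.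

Step 7
Reactants: 13 bridged methyl ketal
Product: 14 bridged-ketal vinylogous ester (7,9-epoxy-4,9-dimethoxy-8-methyl-8-(4-methylpent-3-enyl)-5-prenylbicyclo[3.3.1]non-3-en-2-one)
Conditions: PhI(OAc)2, t-BuOOH, K2CO3 (0.2 equiv), EtOAc, −20 °C
Reagents that add atoms: tert-butyl hydroperoxide, CC(C)(C)OO
Why: Radical allylic oxidation (hydrogen abstraction by tert-butylperoxy radicals, peroxide formation and Kornblum–DeLaMare-type collapse) should take place at C2, the CH2 allylic to the electron-rich enol ether, and turn the enol ether into a vinylogous ester; the prenyl-type alkenes carry less activated allylic hydrogens.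

Step 8
Reactants: 14 bridged-ketal vinylogous ester
Product: 15 7-exo-hydroxy-4-methoxy-8-methyl-8-(4-methylpent-3-enyl)-5-prenylbicyclo[3.3.1]non-3-ene-2,9-dione
Conditions: Me2BBr, CH2Cl2, −78 °C; then aq. NaHCO3
Reagents that add atoms: none
Why: Lewis-acid ketal cleavage: boron binds the bridging oxygen and the C9–O(ring) bond breaks, the only ionisation the cage allows; bromide removes the methyl of the oxocarbenium and hydrolysis of the borinate frees the alcohol, the C7–O bond never being broken.

Step 9
Reactants: 15 7-exo-hydroxy-2,9-dione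
Product: 16 4-methoxy-8-methyl-8-(4-methylpent-3-enyl)-5-prenylbicyclo[3.3.1]non-3-ene-2,7,9-trione
Conditions: Dess–Martin periodinane, CH2Cl2, 0 °C → rt
Reagents that add atoms: none
Why: Dess–Martin oxidation of the secondary alcohol under neutral conditions; the vinylogous ester and the alkenes should be inert and no stereocentre is involved.

Step 10
Reactants: 16 2,7,9-trione
Product: 17 4-methoxy-8-methyl-7-methylidene-8-(4-methylpent-3-enyl)-5-prenylbicyclo[3.3.1]non-3-ene-2,9-dione
Conditions: Ph3PCH3Br, KOt-Bu, THF, 0 → 40 °C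
Reagents that add atoms: methyltriphenylphosphonium bromide, C[P+](c1ccccc1)(c1ccccc1)c1ccccc1.[Br-]
Why: Wittig methylenation; the ylide should attack the C7 ketone, which has one CH2 neighbour, in preference to the bridging C9 ketone (flanked by C1 and quaternary C5 and shielded by the axial C8 methyl) and to the deactivated vinylogous ester carbonyl.

Step 11
Reactants: 17 7-methylidene-2,9-dione
Product: 19 3-trimethylsilyl-7-methylidene-2,9-dione, via C3-lithio vinylogous ester 18 (not isolated)
Conditions: lithium 2,2,6,6-tetramethylpiperidide (LiTMP, from the amine and n-BuLi), Me3SiCl present, THF, −78 °C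
Reagents that add atoms: chlorotrimethylsilane, C[Si](C)(C)Cl
Why: Kinetic deprotonation of the vinylic C3–H of the β-methoxy enone by the hindered amide with in situ silyl capture blocks C3, which would otherwise be metalated faster than the hindered bridgehead C1–H (directed vinyl lithiation and C-silylation).

Step 12
Reactants: 19 3-trimethylsilyl-7-methylidene-2,9-dione; 3 prenyl bromide
Product: 21 1,5-diprenyl-3-trimethylsilyl-7-methylidene-2,9-dione, via C1-lithio bridgehead carbanion 20 (not isolated)
Conditions: LiTMP, THF, −78 → −40 °C; then 3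
Reagents that add atoms: none
Why: Bridgehead lithiation–alkylation: with C3 blocked the amide should remove the C1–H, acidified by the C2 and C9 carbonyls, and the bridgehead carbanion, which cannot invert, is alkylated by SN2 on prenyl bromide with retention.

Step 13
Reactants: 21 1,5-diprenyl-3-trimethylsilyl-7-methylidene-2,9-dione; 22 1-bromo-2-methylprop-1-ene
Product: 24 1,5,7-triprenyl-3-trimethylsilyl-2,9-dione (7-prenyl endo), via endo C7-methylene 9-BBN borane 23 (not isolated)
Conditions: 9-BBN, THF, 0 °C → rt; then 22, PdCl2(dppf) (5 mol %), K3PO4 (aq), DMF, 50 °C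
Reagents that add atoms: none
Why: Hydroboration then B-alkyl Suzuki–Miyaura coupling: 9-BBN should add only to the 1,1-disubstituted C7 methylene (boron on CH2) and deliver hydrogen to C7 from the exo face, the endo face being blocked by the C2–C3–C4 bridge, so the CH2–B arm and hence the new prenyl group are endo; the trisubstituted alkenes and the doubly flanked carbonyls react far more slowly.

Step 14
Reactants: 24 1,5,7-triprenyl-3-trimethylsilyl-2,9-dione
Product: 25 4-methoxy-8-methyl-8-(4-methylpent-3-enyl)-1,5,7-triprenylbicyclo[3.3.1]non-3-ene-2,9-dione (7-prenyl endo)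
Conditions: Bu4NF, THF, 0 °C
Reagents that add atoms: none
Why: Fluoride-induced protodesilylation of the α-silyl enone returns the C3–H; no stereocentre is involved.

Step 15
Reactants: 26 3-hydroxybenzoic acid
Product: 27 tert-butyldimethylsilyl 3-(tert-butyldimethylsilyloxy)benzoate
Conditions: t-BuMe2SiCl (2.2 equiv), imidazole, DMF, rt
Reagents that add atoms: tert-butyl(chloro)dimethylsilane, CC(C)(C)[Si](C)(C)Cl
Why: Silylation of both the phenol and the carboxylic acid (silyl ether and silyl ester formation).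

Step 16
Reactants: 27 bis-silylated 3-hydroxybenzoic acid
Product: 28 3-(tert-butyldimethylsilyloxy)benzoyl chloride
Conditions: (COCl)2, DMF (cat.), CH2Cl2, 0 °C → rt
Reagents that add atoms: oxalyl chloride, ClC(=O)C(Cl)=O
Why: Vilsmeier-type chlorination converts the silyl ester directly into the acid chloride under neutral conditions that should leave the aryl silyl ether in place.

Step 17
Reactants: 25 1,5,7-triprenyl-4-methoxy-2,9-dione; 28 3-(tert-butyldimethylsilyloxy)benzoyl chloride
Product: 30 3-[3-(tert-butyldimethylsilyloxy)benzoyl]-4-methoxy-1,5,7-triprenyl-2,9-dione, via C3-lithio vinylogous ester 29 (not isolated)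
Conditions: LiTMP, THF, −78 °C; then 28
Reagents that add atoms: none
Why: C3 lithiation of the vinylogous ester, now the only acidic position, and C-acylation of the vinyllithium by the aroyl chloride.

Step 18
Reactants: 30 protected target
Product: 31 CNP0406274.1
Conditions: LiOH, dioxane–H2O, 90 °C; then aq. HCl
Reagents that add atoms: lithium hydroxide, [Li+].[OH-]
Why: Hydroxide should cleave the vinylogous methyl ester by conjugate addition–elimination at C4 and remove the base-labile aryl silyl ether; acidification gives the enolised β-triketone without touching the four carbon stereocentres.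

## Compound list

1 | 1,3-dimethoxybenzene | COc1cccc(OC)c1 | starting material
2 | 1,5-dimethoxycyclohexa-1,4-diene | COC1=CCC=C(OC)C1 | intermediate
3 | prenyl bromide (1-bromo-3-methylbut-2-ene) | CC(C)=CCBr | starting material
4 | 6-lithio-1,5-dimethoxycyclohexa-1,4-diene | COC1=CCC=C(OC)C1[Li] | intermediate
5 | 1,5-dimethoxy-6-(3-methylbut-2-en-1-yl)cyclohexa-1,4-diene | COC1=CCC=C(OC)C1CC=C(C)C | intermediate
6 | geraniol | CC(C)=CCC/C(C)=C/CO | starting material
7 | (2R,3R)-2,3-epoxygeraniol, [(2R,3R)-3-methyl-3-(4-methylpent-3-en-1-yl)oxiran-2-yl]methanol | CC(C)=CCC[C@@]1(C)O[C@@H]1CO | intermediate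
8 | [(2R,3R)-3-methyl-3-(4-methylpent-3-en-1-yl)oxiran-2-yl]methyl methanesulfonate | CC(C)=CCC[C@@]1(C)O[C@@H]1COS(C)(=O)=O | intermediate
9 | (2S,3R)-2-(bromomethyl)-3-methyl-3-(4-methylpent-3-en-1-yl)oxirane | CC(C)=CCC[C@@]1(C)O[C@@H]1CBr | intermediate
10 | 6-lithio-1,5-dimethoxy-6-(3-methylbut-2-en-1-yl)cyclohexa-1,4-diene | COC1=CCC=C(OC)C1([Li])CC=C(C)C | intermediate
11 | 1,5-dimethoxy-6-{[(2R,3R)-3-methyl-3-(4-methylpent-3-en-1-yl)oxiran-2-yl]methyl}-6-(3-methylbut-2-en-1-yl)cyclohexa-1,4-diene | CC(C)=CCC[C@@]1(C)O[C@@H]1CC1(CC=C(C)C)C(OC)=CCC=C1OC | intermediate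
12 | C9 O-methyl oxocarbenium triflate of the cyclized 7-exo-trimethylsilyloxy bicycle | CC(C)=CCC[C@@]1(C)[C@H](O[Si](C)(C)C)C[C@]2(CC=C(C)C)C(=[O+]C)[C@H]1CC=C2OC.[O-]S(=O)(=O)C(F)(F)F | intermediate
13 | 7,9-epoxy-4,9-dimethoxy-8-methyl-8-(4-methylpent-3-en-1-yl)-5-(3-methylbut-2-en-1-yl)bicyclo[3.3.1]non-3-ene (oxygen bridge from the exo face of C7 to C9) | CC(C)=CCC[C@@]1(C)[C@H]2C[C@@]3(CC=C(C)C)C(OC)=CC[C@@H]1[C@@]3(OC)O2 | intermediate
14 | 7,9-epoxy-4,9-dimethoxy-8-methyl-8-(4-methylpent-3-en-1-yl)-5-(3-methylbut-2-en-1-yl)bicyclo[3.3.1]non-3-en-2-one | CC(C)=CCC[C@@]1(C)[C@H]2C[C@@]3(CC=C(C)C)C(OC)=CC(=O)[C@@H]1[C@@]3(OC)O2 | intermediate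
15 | 7-exo-hydroxy-4-methoxy-8-methyl-8-(4-methylpent-3-en-1-yl)-5-(3-methylbut-2-en-1-yl)bicyclo[3.3.1]non-3-ene-2,9-dione | CC(C)=CCC[C@@]1(C)[C@H](O)C[C@]2(CC=C(C)C)C(=O)[C@H]1C(=O)C=C2OC | intermediate
16 | 4-methoxy-8-methyl-8-(4-methylpent-3-en-1-yl)-5-(3-methylbut-2-en-1-yl)bicyclo[3.3.1]non-3-ene-2,7,9-trione | CC(C)=CCC[C@@]1(C)C(=O)C[C@]2(CC=C(C)C)C(=O)[C@H]1C(=O)C=C2OC | intermediate
17 | 4-methoxy-8-methyl-7-methylidene-8-(4-methylpent-3-en-1-yl)-5-(3-methylbut-2-en-1-yl)bicyclo[3.3.1]non-3-ene-2,9-dione | CC(C)=CCC[C@@]1(C)C(=C)C[C@]2(CC=C(C)C)C(=O)[C@H]1C(=O)C=C2OC | intermediate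
18 | 3-lithio derivative of 17 | CC(C)=CCC[C@@]1(C)C(=C)C[C@]2(CC=C(C)C)C(=O)[C@H]1C(=O)C([Li])=C2OC | intermediate
19 | 4-methoxy-8-methyl-7-methylidene-8-(4-methylpent-3-en-1-yl)-5-(3-methylbut-2-en-1-yl)-3-(trimethylsilyl)bicyclo[3.3.1]non-3-ene-2,9-dione | CC(C)=CCC[C@@]1(C)C(=C)C[C@]2(CC=C(C)C)C(=O)[C@H]1C(=O)C([Si](C)(C)C)=C2OC | intermediate
20 | 1-lithio derivative of 19 | CC(C)=CCC[C@@]1(C)C(=C)C[C@]2(CC=C(C)C)C(=O)[C@@]1([Li])C(=O)C([Si](C)(C)C)=C2OC | intermediate
21 | 4-methoxy-8-methyl-7-methylidene-8-(4-methylpent-3-en-1-yl)-1,5-bis(3-methylbut-2-en-1-yl)-3-(trimethylsilyl)bicyclo[3.3.1]non-3-ene-2,9-dione | CC(C)=CCC[C@@]1(C)C(=C)C[C@]2(CC=C(C)C)C(=O)[C@@]1(CC=C(C)C)C(=O)C([Si](C)(C)C)=C2OC | intermediate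
22 | 1-bromo-2-methylprop-1-ene | CC(C)=CBr | starting material
23 | 7-endo-[(9-borabicyclo[3.3.1]nonan-9-yl)methyl] derivative from 21 | CC(C)=CCC[C@@]1(C)[C@@H](CB3C4CCCC3CCC4)C[C@]2(CC=C(C)C)C(=O)[C@@]1(CC=C(C)C)C(=O)C([Si](C)(C)C)=C2OC | intermediate
24 | 4-methoxy-8-methyl-8-(4-methylpent-3-en-1-yl)-1,5,7-tris(3-methylbut-2-en-1-yl)-3-(trimethylsilyl)bicyclo[3.3.1]non-3-ene-2,9-dione (7-prenyl endo) | CC(C)=CCC[C@@]1(C)[C@@H](CC=C(C)C)C[C@]2(CC=C(C)C)C(=O)[C@@]1(CC=C(C)C)C(=O)C([Si](C)(C)C)=C2OC | intermediate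
25 | 4-methoxy-8-methyl-8-(4-methylpent-3-en-1-yl)-1,5,7-tris(3-methylbut-2-en-1-yl)bicyclo[3.3.1]non-3-ene-2,9-dione (7-prenyl endo) | CC(C)=CCC[C@@]1(C)[C@@H](CC=C(C)C)C[C@]2(CC=C(C)C)C(=O)[C@@]1(CC=C(C)C)C(=O)C=C2OC | intermediate
26 | 3-hydroxybenzoic acid | OC(=O)c1cccc(O)c1 | starting material
27 | tert-butyldimethylsilyl 3-(tert-butyldimethylsilyloxy)benzoate | CC(C)(C)[Si](C)(C)OC(=O)c1cccc(O[Si](C)(C)C(C)(C)C)c1 | intermediate
28 | 3-(tert-butyldimethylsilyloxy)benzoyl chloride | CC(C)(C)[Si](C)(C)Oc1cccc(C(Cl)=O)c1 | intermediate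
29 | 3-lithio derivative of 25 | CC(C)=CCC[C@@]1(C)[C@@H](CC=C(C)C)C[C@]2(CC=C(C)C)C(=O)[C@@]1(CC=C(C)C)C(=O)C([Li])=C2OC | intermediate
30 | 3-[3-(tert-butyldimethylsilyloxy)benzoyl]-4-methoxy-8-methyl-8-(4-methylpent-3-en-1-yl)-1,5,7-tris(3-methylbut-2-en-1-yl)bicyclo[3.3.1]non-3-ene-2,9-dione | CC(C)=CCC[C@@]1(C)[C@@H](CC=C(C)C)C[C@]2(CC=C(C)C)C(=O)[C@@]1(CC=C(C)C)C(=O)C(C(=O)c1cccc(O[Si](C)(C)C(C)(C)C)c1)=C2OC | intermediate
31 | CNP0406274.1, (1S,5S,7S,8S)-4-hydroxy-3-(3-hydroxybenzoyl)-8-methyl-8-(4-methylpent-3-en-1-yl)-1,5,7-tris(3-methylbut-2-en-1-yl)bicyclo[3.3.1]non-3-ene-2,9-dione | CC(C)=CCC[C@@]1(C)[C@@H](CC=C(C)C)C[C@]2(CC=C(C)C)C(=O)[C@@]1(CC=C(C)C)C(=O)C(C(=O)c1cccc(O)c1)=C2O | target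

## Step count and risks

Total step count: 18 (steps 3–4 and 15–16 are side branches).
Longest linear sequence: 14 steps (1, 2, 5–14, 17, 18).

Steps most likely to fail:

**Step 12 (C1 prenylation).** The bridgehead carbanion is hemmed in by quaternary C8 and by the C2 and C9 carbonyls. It may form incompletely or couple too slowly with the γ,γ-disubstituted allylic bromide, so that proton return from the amine or attack through oxygen takes over. Fallback, from 19 back to 21: the same lithiation is quenched with the smaller, more reactive allyl bromide to give 1-allyl-4-methoxy-8-methyl-7-methylidene-8-(4-methylpent-3-enyl)-5-prenyl-3-(trimethylsilyl)bicyclo[3.3.1]non-3-ene-2,9-dione F4. Cross-metathesis of F4 with 2-methyl-2-butene as solvent (second-generation Grubbs catalyst, CH2Cl2, 40 °C) then turns the allyl into the prenyl group of 21. The hindered 1,1-disubstituted C7 methylene and the trisubstituted alkenes should not take part.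

**Step 13 (hydroboration and B-alkyl coupling).** Transmetalation of the β-branched primary borane, which is flanked by quaternary C8, may be slow, so that protodeboronation and β-hydride elimination compete with C–C bond formation. Any leakage of the hydroboration to the endo face would also surface here as the 7-exo epimer. Fallback, from 21 back to 24: borane 23 is oxidised in the flask (H2O2, NaOH, 0 °C) to the 7-endo-hydroxymethyl compound F5. F5 is converted (I2, PPh3, imidazole, CH2Cl2) into the 7-endo-iodomethyl compound F6. F6 is joined to 22 by nickel-catalysed reductive cross-electrophile coupling (NiBr2(dme) cat., 4,4'-di-tert-butyl-2,2'-bipyridine, Zn, DMA, rt) to give 24.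

**Step 6 (key cyclization).** The silyl-activated epoxide may be intercepted by the trisubstituted prenyl alkene on C5 (closure of a six-membered carbocycle that ends in a 2-propyl cation) in competition with the enol ether. Fallback, from 2 back to 13: the prenyl group is carried through the cyclization as a much less nucleophilic allyl group. Diene 2 is alkylated (t-BuLi; allyl bromide) to 6-allyl-1,5-dimethoxycyclohexa-1,4-diene F1. F1 is alkylated again (t-BuLi; 9) to 6-allyl-6-(epoxygeranyl)-1,5-dimethoxycyclohexa-1,4-diene F2. F2 is cyclized under the conditions of step 6 to the 5-allyl bridged methyl ketal F3. Cross-metathesis of F3 with 2-methyl-2-butene (second-generation Grubbs catalyst) gives 13.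

## Further compounds

F1 | step 6 | 6-allyl-1,5-dimethoxycyclohexa-1,4-diene | COC1=CCC=C(OC)C1CC=C
F2 | step 6 | 6-allyl-1,5-dimethoxy-6-{[(2R,3R)-3-methyl-3-(4-methylpent-3-en-1-yl)oxiran-2-yl]methyl}cyclohexa-1,4-diene | CC(C)=CCC[C@@]1(C)O[C@@H]1CC1(CC=C)C(OC)=CCC=C1OC
F3 | step 6 | 5-allyl-7,9-epoxy-4,9-dimethoxy-8-methyl-8-(4-methylpent-3-en-1-yl)bicyclo[3.3.1]non-3-ene | CC(C)=CCC[C@@]1(C)[C@H]2C[C@@]3(CC=C)C(OC)=CC[C@@H]1[C@@]3(OC)O2
F4 | step 12 | 1-allyl-4-methoxy-8-methyl-7-methylidene-8-(4-methylpent-3-en-1-yl)-5-(3-methylbut-2-en-1-yl)-3-(trimethylsilyl)bicyclo[3.3.1]non-3-ene-2,9-dione | CC(C)=CCC[C@@]1(C)C(=C)C[C@]2(CC=C(C)C)C(=O)[C@@]1(CC=C)C(=O)C([Si](C)(C)C)=C2OC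
F5 | step 13 | 7-endo-(hydroxymethyl)-4-methoxy-8-methyl-8-(4-methylpent-3-en-1-yl)-1,5-bis(3-methylbut-2-en-1-yl)-3-(trimethylsilyl)bicyclo[3.3.1]non-3-ene-2,9-dione | CC(C)=CCC[C@@]1(C)[C@@H](CO)C[C@]2(CC=C(C)C)C(=O)[C@@]1(CC=C(C)C)C(=O)C([Si](C)(C)C)=C2OC
F6 | step 13 | 7-endo-(iodomethyl)-4-methoxy-8-methyl-8-(4-methylpent-3-en-1-yl)-1,5-bis(3-methylbut-2-en-1-yl)-3-(trimethylsilyl)bicyclo[3.3.1]non-3-ene-2,9-dione | CC(C)=CCC[C@@]1(C)[C@@H](CI)C[C@]2(CC=C(C)C)C(=O)[C@@]1(CC=C(C)C)C(=O)C([Si](C)(C)C)=C2OC
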